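## Structural features

The target is a linear B-type proanthocyanidin tetramer: four 2-arylchroman-3-ol units, each with a phloroglucinol-derived ring A fused to a pyran ring C and a pendant ring B, which is a catechol in units 1, 3 and 4 (epicatechin) and a 4-hydroxyphenyl group in unit 2 (epiafzelechin). The units are joined by three aryl–methine bonds, C4(unit 1)–C6(unit 2), C4(unit 2)–C8(unit 3) and C4(unit 3)–C6(unit 4), so two of the three links are of the 4→6 type that ordinary cationic couplings disfavour. There are eleven stereocentres: C2 and C3 are R,R and cis in every unit, and in units 1 to 3 the C4 aryl group is trans to the 3-hydroxyl (4β), which gives three contiguous C2–C3–C4 triads. The fifteen phenols are sensitive to air and base, the interflavan bonds and the benzylic C2–O1 bonds are cleaved by acid, and every ring A is a strong carbon nucleophile with more than one free position. The real difficulty is therefore regiocontrol (C6 against C8) and stopping each arylation after one bond, more than the configuration at C4, which follows the 3-substituent. Ring A of unit 2 is attached to unit 1 through the carbon para to O1 and between O5 and O7; seen from unit 1 it is a 2,4,6-trioxygenated phenyl group that is symmetric about its long axis, so the 4→6 link needs no regiocontrol if this ring is brought in as such and its para oxygen stays distinguishable. The key step uses this together with the trans O3/C4-aryl relationship in ring C of unit 1: anti attack of C4a of ring A on C4 of a trans C3–C4 oxirane forms C4–C4a, closes ring C and sets C4.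

## Logic of the disconnections

27 to 26: fifteen O–benzyl bonds and the C8–Br bond of unit 4 are cut. Benzyl ethers are chosen because they come off without acid or base, and the bromine leaves in the same operation. All earlier chemistry then runs on non-oxidisable ethers. The forward step must remove sixteen groups without breaking the benzylic C2–O1 or interflavan bonds.

26 to 20 and 25: the central C4(unit 2)–C8(unit 3) bond is cut. It divides the molecule into two dimers of similar size, and a C4 cation next to a cis-2,3 unit is captured trans to O3. The forward step needs C4 of unit 2 in 20 to ionise and 25 to react only at C8 of unit 3; the bromine at C8 of unit 4 and an excess of 25 are meant to secure this.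

25 to 23 and 24, both to 22, then to 21: the C4(unit 3)–C6(unit 4) bond, the C4–O bond of 24, the C8–Br bond of 23 and four O–benzyl bonds are cut. Both units are then the natural monomer 21. The forward coupling must go to the hindered C6, which is forced by the bromine at C8; the same bromine later blocks C8 of unit 4 in 25.

20 to 19: the C4–O bond of unit 2 is cut (an oxidation-level adjustment). This leaves a dimer with a plain methylene at C4 of unit 2. The forward step must abstract hydride from that methylene and not from the C4 methine or the C2 positions.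

19 to 18, then to 14 and 17; 17 to 16 to 15: the C4–C4a bond of unit 2 is cut (oxirane–arene closure), then the O1–C2 ether bond, then the oxirane C–O bonds and the vinyl–carbinol bond. Ring A of unit 2 is already in place in 14 and has two equivalent positions ortho to its free oxygen, so unit 2 reduces to a three-carbon epoxy alcohol. The etherification must invert cleanly and the closure must be 6-endo at a primary oxirane carbon.

14 to 13: the O–S bond of the para sulfonate is cut. This is the point at which the para oxygen of the future ring A of unit 2 is distinguished from its two neighbours. The forward step must free this one oxygen without touching benzyl ethers.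

13 to 12 (key): the C4–C4a bond of unit 1 is cut. This opens ring C, removes the C4 stereocentre and gives an acyclic aryl ether of a trans oxirane. The forward step must be an anti opening at the benzylic oxirane carbon by the symmetric 3,5-dioxygenated aryl ether, 6-endo, and faster than hydride shift.

12 to 10 and 11: the aryl ether C2–O1 bond is cut. The nucleophilic ring becomes a commercial symmetric phenol, and the ether is made only after the alkene has been epoxidised, so no 1,3-diarylallyl cation can form. The forward step must invert the carbinol without ionisation and without opening the oxirane.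

10 to 9 to 8: the two oxirane C–O bonds are cut back to an E-alkene and the carbinol C–H bond back to a ketone. The three stereocentres of 10 reduce to none. Both forward steps must be reagent-controlled.

8 to 3 and 5 (through 6 and 7); 3 to 2 to 1; 5 to 4: the enone C=C bond, four O–benzyl bonds and one O–S bond are cut. Three commercial aromatics remain. The forward condensation must avoid hydroxide, and the sulfonylation of 1 must select the para hydroxyl.

## Other disconnections considered

Alternative 1: The cut is C4(unit 3)–C6(unit 4), made intramolecularly. The two 5-oxygens are joined by a diisopropylsilylene bridge in A2, which carries a 4-ethoxy group on unit 3. A boron Lewis acid ionises C4, and only C6 of unit 4 can close the eight-membered dibenzo-dioxasilocine A1.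
- In its favour: regiochemistry comes from ring size and not from a blocking atom, the two halves react 1:1, and no halogen is carried.
- Against it here: both monomers need their 5-hydroxyl told apart from the 7-hydroxyl before the tether can be built, which costs several protecting-group steps per unit. The β orientation at C4 must be compatible with the medium ring. After the silicon is removed, C8 of unit 4 is unblocked, so the later union with unit 2 would have three free ring A positions to choose from.
- Comparison with steps 15 to 18: A1 is the better on material economy of the coupling, since no excess of a partner is needed. It is the equal on mechanism, since both use a C4 cation captured trans to O3. It is longer, and it leaves the next coupling less controlled than the bromine of 25, which serves twice.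

Alternative 2: The cuts are C3–C4 and O1–C2 of unit 2. The benzhydrol A4 (ring A phenol of unit 2 with the unit 3–unit 4 half on the future C4) loses water to an ortho-quinone methide. This is trapped by an O-benzylglycolyl ammonium enolate bound to a chiral isothiourea; conjugate addition and lactonisation give the 3,4-trans dihydrocoumarin A3.
- In its favour: two bonds and two stereocentres (C3, C4) are set in one catalyst-controlled event. The lower half enters by carbonyl addition, so no C4 cation, no oxidation of an advanced dimer and no excess of the lower half are needed. On convergence at C4 it is the better of the two plans.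
- Against it: the lactone carbon must still become C2 with a 4-benzyloxyphenyl group cis to O3 (aryl addition, then reductive removal of the hemiketal oxygen, with uncertain facial control). The quinone methide would carry two very electron-rich, hindered aryl groups, which lowers its electrophilicity. Alkoxy-substituted ammonium enolates are less well behaved than alkyl or aryl ones. Catalyst control must override a large chiral substrate with restricted rotation, and metalation at C8 of unit 3 alone requires a halogen there and nowhere else.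
- Comparison with steps 12 to 14 and 19: the chosen plan relies on substrate-inherent trans selectivity at C4 and sets C2 and C3 of unit 2 before ring closure; A3 is weaker at C2 and would probably need two to three more steps after the annulation.

Alternative 3: The cut is O1–C2 of unit 1. The open-chain phenol A6, with C3 and C4 already set, is oxidised by a high-potential quinone at the C2 methylene next to the 3,4-dibenzyloxyphenyl ring, and the ring A phenol captures the cation to give A5.
- In its favour: no oxirane is handled. A5 already has O3 benzylated and the para oxygen as an acetal that comes off under mild acid, so on protecting-group economy it is the better intermediate compared with 13 and 14. The ring formed and the three aromatic building blocks are the same as in the chosen plan.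
- Against it: C2 is created last under cation control, and capture anti to the 3-benzyloxy group would give the 2,3-trans isomer. The oxidant also meets a more hydridic C–H, the C4 methine between two trioxygenated rings, and an oxidisable free phenol. A6 needs a diarylmethine stereocentre whose two aryl groups differ only in protecting-group pattern, which is hard to set enantioselectively.
- Comparison: the chosen step sets C4 by a stereospecific opening and leaves C2 and C3 to reagent-controlled steps 5 to 7. The step count is probably similar.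

Key step: step 8

Remarks before the steps:
- Design: the stereochemistry of the epoxy ether 12 and of the chroman 13 was checked against unit 1 of the target and agrees. A silyl ether on the para oxygen would not survive benzylation or enolate chemistry next to a formyl group, and a donor there would let the oxirane ionise on its own. The para oxygen is therefore carried as a tosylate, and the oxirane is made before the aryl ether so that no 1,3-diarylallyl cation can scramble the etherification.
- Assumption: in the oxazaborolidine reduction of 8 the aryl group takes the larger-substituent role, so the (S)-catalyst gives (R)-9; if the sense proves opposite, the (R)-catalyst is used.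
- Assumption: the L-series Shi ketone (made from L-sorbose), the tartrate and the oxazaborolidine are bought; catalysts are not counted as steps.

## Route

Step 1
Reactants: 1 2,4,6-trihydroxybenzaldehyde
Product: 2 3,5-dihydroxy-4-formylphenyl 4-methylbenzenesulfonate
Conditions: TsCl (1.0 equiv), K2CO3 (1.1 equiv), acetone, 0 °C → rt
Reagents that add atoms: 4-toluenesulfonyl chloride, Cc1ccc(cc1)S(Cl)(=O)=O
Why: The hydroxyl para to the formyl group is the most acidic and is not held in a hydrogen bond to the carbonyl, so monosulfonylation should go there; selective sulfonylation of the para hydroxyl of polyhydroxy aryl carbonyl compounds is a standard tactic.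

Step 2
Reactants: 2 3,5-dihydroxy-4-formylphenyl 4-methylbenzenesulfonate
Product: 3 3,5-bis(benzyloxy)-4-formylphenyl 4-methylbenzenesulfonate
Conditions: BnBr (2.4 equiv), K2CO3, DMF, rt → 45 °C
Reagents that add atoms: benzyl bromide, BrCc1ccccc1
Why: Williamson etherification of the two remaining phenols; dry carbonate in DMF alkylates faster than it attacks an aryl sulfonate.

Step 3
Reactants: 4 3',4'-dihydroxyacetophenone
Product: 5 1-[3,4-bis(benzyloxy)phenyl]ethanone
Conditions: BnBr (2.3 equiv), K2CO3, DMF, 60 °C
Reagents that add atoms: benzyl bromide, BrCc1ccccc1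
Why: Williamson etherification of a catechol; no competing site.

Step 4
Reactants: 3 3,5-bis(benzyloxy)-4-formylphenyl 4-methylbenzenesulfonate; 5 1-[3,4-bis(benzyloxy)phenyl]ethanone
Product: 8 (E)-1-[3,4-bis(benzyloxy)phenyl]-3-[2,6-bis(benzyloxy)-4-(tosyloxy)phenyl]prop-2-en-1-one, via aldol adduct 6 (not isolated), via aldol mesylate 7 (not isolated)
Conditions: 5, LiN(SiMe3)2, THF, −78 °C; then 3; then MsCl, Et3N, −78 °C → rt
Reagents that add atoms: none
Why: Directed aldol addition of the lithium enolate of 5 to the aldehyde, mesylation of the aldolate and E1cB elimination give the E-enone, the Claisen–Schmidt product reached without hydroxide, which would cleave an aryl sulfonate para to a carbonyl group. The stereocentre of 6 and 7 is lost in the elimination.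

Step 5
Reactants: 8 (E)-1-[3,4-bis(benzyloxy)phenyl]-3-[2,6-bis(benzyloxy)-4-(tosyloxy)phenyl]prop-2-en-1-one
Product: 9 (R,E)-1-[3,4-bis(benzyloxy)phenyl]-3-[2,6-bis(benzyloxy)-4-(tosyloxy)phenyl]prop-2-en-1-ol
Conditions: (S)-1-methyl-3,3-diphenyltetrahydro-1H,3H-pyrrolo[1,2-c][1,3,2]oxazaborole (20 mol %), BH3·SMe2, THF, −30 °C; MeOH quench; base-washed silica
Reagents that add atoms: none
Why: Corey–Bakshi–Shibata reduction gives 1,2-reduction of the enone with hydride delivered to one carbonyl face inside the catalyst–borane–ketone complex; this sets the carbinol, which after inversion in step 7 becomes C2 of unit 1. The acid-labile diarylallyl alcohol is kept away from acid.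

Step 6
Reactants: 9 (R,E)-1-[3,4-bis(benzyloxy)phenyl]-3-[2,6-bis(benzyloxy)-4-(tosyloxy)phenyl]prop-2-en-1-ol
Product: 10 (S)-[3,4-bis(benzyloxy)phenyl]{(2S,3S)-3-[2,6-bis(benzyloxy)-4-(tosyloxy)phenyl]oxiran-2-yl}methanol (erythro epoxy alcohol, trans oxirane)
Conditions: 1,2:4,5-di-O-isopropylidene-β-L-erythro-2,3-hexodiulo-2,6-pyranose (30 mol %), KHSO5 (as Oxone), K2CO3, Bu4NHSO4, MeCN/CH2(OMe)2/aq. Na2B4O7 buffer (pH about 10.5), 0 °C
Reagents that add atoms: potassium peroxymonosulfate, [K+].[O-]S(=O)(=O)OO
Why: Shi epoxidation: the chiral dioxirane transfers oxygen to one face of the E-alkene through a spiro transition state, so both oxirane carbons are set by the reagent and the E geometry becomes the trans oxirane; the L-series ketone is the one that gives the (S,S) sense. Free hydroxyl groups are tolerated, the basic medium protects the oxirane, and the para sulfonate keeps it from ionising.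

Step 7
Reactants: 10 (S)-[3,4-bis(benzyloxy)phenyl]{(2S,3S)-3-[2,6-bis(benzyloxy)-4-(tosyloxy)phenyl]oxiran-2-yl}methanol; 11 3,5-bis(benzyloxy)phenol
Product: 12 3,5-bis(benzyloxy)phenyl ether of C1-inverted 10: (R)-configured aryloxy carbon, threo to the unchanged trans oxirane
Conditions: PPh3, DIAD, toluene/THF, 0 °C → rt
Reagents that add atoms: none
Why: Mitsunobu etherification with SN2 inversion at the carbinol turns the erythro alcohol into the threo ether, the relationship that maps onto 2,3-cis. The oxirane next to the reacting carbon disfavours ionisation, and aryl oxiranyl carbinols are established substrates for this etherification with 11.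

Step 8
Reactants: 12 3,5-bis(benzyloxy)phenyl ether of C1-inverted 10
Product: 13 (2R,3R)-5,7,3',4'-tetra-O-benzyl-4β-[2,6-bis(benzyloxy)-4-(tosyloxy)phenyl]epicatechin (2,3-cis, 3,4-trans, 3-hydroxyl free)
Conditions: BF3·OEt2 (0.5 equiv), CH2Cl2, −78 → −40 °C; Et3N quench
Reagents that add atoms: none
Why: BF3 coordinates the oxirane oxygen and lengthens the C4–O bond, which is benzylic to a ring with two ortho benzyloxy groups; the ortho carbon of the 3,5-dibenzyloxyphenyl ether, activated by an ortho and a para oxygen, attacks C4 from the side opposite the leaving oxygen (Friedel–Crafts alkylation), and loss of a proton restores the arene and frees the 3-hydroxyl. The closest known reaction type is the Lewis-acid-promoted intramolecular oxirane–arene cyclisation of aryl 2,3-epoxypropyl ethers to chroman-3-ols. Ring C closes in the 6-endo mode, with both oxirane carbons in the new ring. The one new stereocentre, C4, is set by inversion of the aryl-bearing oxirane carbon, which places the aryl group trans to O3 (4β); a more ionised pathway should converge on the same 3,4-trans chroman, which is the more stable one. C2 and C3 are carried over unchanged from 12 and are cis. The step needs attack at C4 and not at C3, which the benzylic activation secures, since 5-exo attack at C3 would be neither benzylic nor free of the inductive pull of the C2 ether. It needs a single site of C-alkylation, which the symmetry of the nucleophilic ring secures. It needs ring closure to outrun the 1,2-hydride shift to a ketone, for which the low temperature, the intramolecular nucleophile and the para sulfonate, which keeps the opening from becoming a free cation, are relied on.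

Step 9
Reactants: 13 (2R,3R)-5,7,3',4'-tetra-O-benzyl-4β-[2,6-bis(benzyloxy)-4-(tosyloxy)phenyl]epicatechin
Product: 14 (2R,3R)-5,7,3',4'-tetra-O-benzyl-4β-[2,6-bis(benzyloxy)-4-hydroxyphenyl]epicatechin
Conditions: KOH, MeOH/THF/H2O, 60 °C, argon; then dilute aq. HCl to pH 6
Reagents that add atoms: none
Why: Hydroxide attacks sulfur and the phenoxide leaves (standard cleavage of an aryl tosylate); benzyl ethers and the chroman are inert, and with ring B fully benzylated there is no quinone methide route to epimerise C2.

Step 10
Reactants: 15 4-(benzyloxy)benzaldehyde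
Product: 16 racemic 1-[4-(benzyloxy)phenyl]prop-2-en-1-ol
Conditions: CH2=CHMgBr, THF, 0 °C; sat. aq. NH4Cl
Reagents that add atoms: vinylmagnesium bromide, C=C[Mg]Br
Why: Grignard 1,2-addition to an aldehyde; the new stereocentre is racemic and is resolved in step 11.

Step 11
Reactants: 16 racemic 1-[4-(benzyloxy)phenyl]prop-2-en-1-ol
Product: 17 (S)-[4-(benzyloxy)phenyl][(R)-oxiran-2-yl]methanol (erythro)
Conditions: Ti(OiPr)4 (0.2 equiv), diisopropyl L-(+)-tartrate (0.25 equiv), t-BuOOH (0.55 equiv), 4 Å molecular sieves, CH2Cl2, −20 °C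
Reagents that add atoms: tert-butyl hydroperoxide, CC(C)(C)OO
Why: Sharpless kinetic resolution: the titanium tartrate complex epoxidises the (R)-carbinol enantiomer fast and on the face that gives the erythro product, so carbinol and oxirane carbon are set together, while the (S)-alcohol is left and separated. At most half of 16 can be used.

Step 12
Reactants: 14 (2R,3R)-5,7,3',4'-tetra-O-benzyl-4β-[2,6-bis(benzyloxy)-4-hydroxyphenyl]epicatechin; 17 (S)-[4-(benzyloxy)phenyl][(R)-oxiran-2-yl]methanol
Product: 18 (R)-[4-(benzyloxy)phenyl][(R)-oxiran-2-yl]methyl ether of the phenol 14 (threo)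
Conditions: PPh3, DIAD, toluene/THF, 0 °C → rt
Reagents that add atoms: none
Why: Mitsunobu etherification with inversion at the carbinol of 17 (erythro to threo); this is the known way to join a phenol to an aryl oxiranyl carbinol. The 3-hydroxyl of 14, secondary and flanked by two aryl-bearing carbons, is too hindered to compete.

Step 13
Reactants: 18 (R)-[4-(benzyloxy)phenyl][(R)-oxiran-2-yl]methyl ether of the phenol 14
Product: 19 5,7,3',4'-tetra-O-benzylepicatechin-(4β→6)-5,7,4'-tri-O-benzylepiafzelechin (both 3-hydroxyls free)
Conditions: AuCl3 (5 mol %), AgOTf (15 mol %), ClCH2CH2Cl, 0 °C → rt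
Reagents that add atoms: none
Why: Gold-promoted intramolecular oxirane–arene cyclisation, the established route from aryl 2,3-epoxypropyl ethers to chroman-3-ols: a carbon ortho to the new ether oxygen attacks the primary oxirane carbon (6-endo), closing ring C of unit 2. The two ortho positions are equivalent, so the unit 1 substituent ends at C6; no stereocentre is formed, and C2 and C3 come from 18 as 2,3-cis.

Step 14
Reactants: 19 5,7,3',4'-tetra-O-benzylepicatechin-(4β→6)-5,7,4'-tri-O-benzylepiafzelechin
Product: 20 4β-(2-hydroxyethoxy) derivative of 19 at C4 of unit 2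
Conditions: DDQ (1.5 equiv), HOCH2CH2OH (10 equiv), DMAP (cat.), CH2Cl2, rt
Reagents that add atoms: ethylene glycol, OCCO
Why: Benzylic oxidation by hydride abstraction at the C4 methylene, whose cation is stabilised by the three oxygens of ring A, followed by capture by the glycol trans to O3; this is the standard activation of benzylated flavan-3-ols. The C4 methine of unit 1 is hindered and poorly aligned with its ring π systems, and the configuration at the new C4 is immaterial because it is ionised again in step 19.

Step 15
Reactants: 21 (−)-epicatechin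
Product: 22 5,7,3',4'-tetra-O-benzyl-(−)-epicatechin
Conditions: BnBr (4.4 equiv), K2CO3, DMF, 0 °C → rt
Reagents that add atoms: benzyl bromide, BrCc1ccccc1
Why: Williamson etherification of the four phenols; carbonate is too weak to alkylate the 3-hydroxyl or to epimerise C2.

Step 16
Reactants: 22 5,7,3',4'-tetra-O-benzyl-(−)-epicatechin
Product: 23 8-bromo-5,7,3',4'-tetra-O-benzyl-(−)-epicatechin
Conditions: NBS (1.0 equiv), CH2Cl2, −78 °C → rt
Reagents that add atoms: N-bromosuccinimide, O=C1CCC(=O)N1Br
Why: Electrophilic aromatic bromination; in benzylated flavan-3-ols C8 is the most reactive ring A position, so one equivalent blocks C8 and leaves C6 free.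

Step 17
Reactants: 22 5,7,3',4'-tetra-O-benzyl-(−)-epicatechin
Product: 24 4β-(2-hydroxyethoxy)-5,7,3',4'-tetra-O-benzyl-(−)-epicatechin
Conditions: DDQ (1.5 equiv), HOCH2CH2OH (10 equiv), DMAP (cat.), CH2Cl2, rt
Reagents that add atoms: ethylene glycol, OCCO
Why: Same benzylic oxidation as step 14 on the monomer, for which it is well established; the glycol adds trans to the 3-hydroxyl.

Step 18
Reactants: 24 4β-(2-hydroxyethoxy)-5,7,3',4'-tetra-O-benzyl-(−)-epicatechin; 23 8-bromo-5,7,3',4'-tetra-O-benzyl-(−)-epicatechin
Product: 25 5,7,3',4'-tetra-O-benzylepicatechin-(4β→6)-8-bromo-5,7,3',4'-tetra-O-benzylepicatechin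
Conditions: 23 (3 equiv), BF3·OEt2, CH2Cl2, −78 → −30 °C
Reagents that add atoms: none
Why: Lewis-acid ionisation of the 4-alkoxy group and Friedel–Crafts capture of the C4 cation; with C8 brominated the only ring A position of 23 is C6, and attack anti to the 3-hydroxyl of the cis-2,3 cation gives the 4β bond. The excess of the cheap monomer 23 suppresses self-condensation of 24 through its own free C8.

Step 19
Reactants: 20 4β-(2-hydroxyethoxy) derivative of 19; 25 5,7,3',4'-tetra-O-benzylepicatechin-(4β→6)-8-bromo-5,7,3',4'-tetra-O-benzylepicatechin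
Product: 26 pentadeca-O-benzyl tetramer brominated at C8 of unit 4: unit 1-(4β→6)-unit 2-(4β→8)-unit 3-(4β→6)-unit 4, all 3-hydroxyls free
Conditions: 25 (2.5 equiv, excess recovered), BF3·OEt2, CH2Cl2, −78 → −30 °C
Reagents that add atoms: none
Why: The same cationic interflavan coupling as step 18: C4 of unit 2 is ionised and captured trans to its 3-hydroxyl (4β). In 25, C8 of unit 4 is blocked by bromine, and C8 of unit 3 is the usual and more accessible site of chain extension compared with C6.

Step 20
Reactants: 26 pentadeca-O-benzyl tetramer brominated at C8 of unit 4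
Product: 27 epicatechin-(4β→6)-epiafzelechin-(4β→8)-epicatechin-(4β→6)-epicatechin (CNP0103636.1)
Conditions: H2 (1 atm), Pd(OH)2/C, NaOAc (1.5 equiv), THF/MeOH/H2O, rt
Reagents that add atoms: none
Why: Hydrogenolysis removes the fifteen benzyl ethers and reduces the aryl bromide in one operation; acetate buffers the hydrogen bromide so that the acid-labile interflavan bonds are not exposed to strong acid, and no stereocentre is touched.

## Compound list

1 | 2,4,6-trihydroxybenzaldehyde | O=Cc1c(O)cc(O)cc1O | starting material
2 | 3,5-dihydroxy-4-formylphenyl 4-methylbenzenesulfonate | O=Cc1c(O)cc(OS(=O)(=O)c2ccc(C)cc2)cc1O | intermediate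
3 | 3,5-bis(benzyloxy)-4-formylphenyl 4-methylbenzenesulfonate | O=Cc1c(OCc2ccccc2)cc(OS(=O)(=O)c2ccc(C)cc2)cc1OCc2ccccc2 | intermediate
4 | 3',4'-dihydroxyacetophenone | CC(=O)c1ccc(O)c(O)c1 | starting material
5 | 1-[3,4-bis(benzyloxy)phenyl]ethanone | CC(=O)c1ccc(OCc2ccccc2)c(OCc2ccccc2)c1 | intermediate
6 | racemic 1-[3,4-bis(benzyloxy)phenyl]-3-[2,6-bis(benzyloxy)-4-(tosyloxy)phenyl]-3-hydroxypropan-1-one (lithium alkoxide in the flask) | O=C(CC(O)c1c(OCc2ccccc2)cc(OS(=O)(=O)c2ccc(C)cc2)cc1OCc2ccccc2)c1ccc(OCc2ccccc2)c(OCc2ccccc2)c1 | intermediate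
7 | racemic 1-[3,4-bis(benzyloxy)phenyl]-3-[2,6-bis(benzyloxy)-4-(tosyloxy)phenyl]-3-(mesyloxy)propan-1-one | O=C(CC(OS(C)(=O)=O)c1c(OCc2ccccc2)cc(OS(=O)(=O)c2ccc(C)cc2)cc1OCc2ccccc2)c1ccc(OCc2ccccc2)c(OCc2ccccc2)c1 | intermediate
8 | (E)-1-[3,4-bis(benzyloxy)phenyl]-3-[2,6-bis(benzyloxy)-4-(tosyloxy)phenyl]prop-2-en-1-one | O=C(/C=C/c1c(OCc2ccccc2)cc(OS(=O)(=O)c2ccc(C)cc2)cc1OCc2ccccc2)c1ccc(OCc2ccccc2)c(OCc2ccccc2)c1 | intermediate
9 | (R,E)-1-[3,4-bis(benzyloxy)phenyl]-3-[2,6-bis(benzyloxy)-4-(tosyloxy)phenyl]prop-2-en-1-ol | O[C@@H](c1ccc(OCc2ccccc2)c(OCc2ccccc2)c1)/C=C/c1c(OCc2ccccc2)cc(OS(=O)(=O)c2ccc(C)cc2)cc1OCc2ccccc2 | intermediate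
10 | (S)-[3,4-bis(benzyloxy)phenyl]{(2S,3S)-3-[2,6-bis(benzyloxy)-4-(tosyloxy)phenyl]oxiran-2-yl}methanol | O[C@@H](c1ccc(OCc2ccccc2)c(OCc2ccccc2)c1)[C@@H]3O[C@H]3c1c(OCc2ccccc2)cc(OS(=O)(=O)c2ccc(C)cc2)cc1OCc2ccccc2 | intermediate
11 | 3,5-bis(benzyloxy)phenol | Oc1cc(OCc2ccccc2)cc(OCc2ccccc2)c1 | starting material
12 | 3,5-bis(benzyloxy)phenyl ether of C1-inverted 10 (threo; (R)-aryloxy carbon; trans oxirane) | c9ccccc9COc1cc(OCc9ccccc9)cc(O[C@H](c2ccc(OCc9ccccc9)c(OCc9ccccc9)c2)[C@@H]6O[C@H]6c2c(OCc9ccccc9)cc(OS(=O)(=O)c8ccc(C)cc8)cc2OCc9ccccc9)c1 | intermediate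
13 | (2R,3R)-5,7,3',4'-tetra-O-benzyl-4β-[2,6-bis(benzyloxy)-4-(tosyloxy)phenyl]epicatechin | c9ccccc9COc1cc(OCc9ccccc9)c2c(c1)O[C@H](c1ccc(OCc9ccccc9)c(OCc9ccccc9)c1)[C@H](O)[C@H]2c1c(OCc9ccccc9)cc(OS(=O)(=O)c8ccc(C)cc8)cc1OCc9ccccc9 | intermediate
14 | (2R,3R)-5,7,3',4'-tetra-O-benzyl-4β-[2,6-bis(benzyloxy)-4-hydroxyphenyl]epicatechin | c9ccccc9COc1cc(OCc9ccccc9)c2c(c1)O[C@H](c1ccc(OCc9ccccc9)c(OCc9ccccc9)c1)[C@H](O)[C@H]2c1c(OCc9ccccc9)cc(O)cc1OCc9ccccc9 | intermediate
15 | 4-(benzyloxy)benzaldehyde | O=Cc1ccc(OCc2ccccc2)cc1 | starting material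
16 | racemic 1-[4-(benzyloxy)phenyl]prop-2-en-1-ol | OC(C=C)c1ccc(OCc2ccccc2)cc1 | intermediate
17 | (S)-[4-(benzyloxy)phenyl][(R)-oxiran-2-yl]methanol | O[C@@H](c1ccc(OCc2ccccc2)cc1)[C@@H]3OC3 | intermediate
18 | (R)-[4-(benzyloxy)phenyl][(R)-oxiran-2-yl]methyl ether of 14 | c9ccccc9COc1cc(OCc9ccccc9)c2c(c1)O[C@H](c1ccc(OCc9ccccc9)c(OCc9ccccc9)c1)[C@H](O)[C@H]2c1c(OCc9ccccc9)cc(O[C@H](c3ccc(OCc9ccccc9)cc3)[C@@H]4OC4)cc1OCc9ccccc9 | intermediate
19 | 5,7,3',4'-tetra-O-benzylepicatechin-(4β→6)-5,7,4'-tri-O-benzylepiafzelechin | c9ccccc9COc1ccc([C@H]2Oc3cc(OCc9ccccc9)c([C@H]4c5c(OCc9ccccc9)cc(OCc9ccccc9)cc5O[C@H](c5ccc(OCc9ccccc9)c(OCc9ccccc9)c5)[C@@H]4O)c(OCc9ccccc9)c3C[C@H]2O)cc1 | intermediate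
20 | 4β-(2-hydroxyethoxy) derivative of 19 (C4 of unit 2) | c9ccccc9COc1ccc([C@H]2Oc3cc(OCc9ccccc9)c([C@H]4c5c(OCc9ccccc9)cc(OCc9ccccc9)cc5O[C@H](c5ccc(OCc9ccccc9)c(OCc9ccccc9)c5)[C@@H]4O)c(OCc9ccccc9)c3[C@H](OCCO)[C@H]2O)cc1 | intermediate
21 | (−)-epicatechin | Oc1cc(O)c2c(c1)O[C@H](c1ccc(O)c(O)c1)[C@H](O)C2 | starting material
22 | 5,7,3',4'-tetra-O-benzyl-(−)-epicatechin | c9ccccc9COc1cc(OCc9ccccc9)c2c(c1)O[C@H](c1ccc(OCc9ccccc9)c(OCc9ccccc9)c1)[C@H](O)C2 | intermediate
23 | 8-bromo-5,7,3',4'-tetra-O-benzyl-(−)-epicatechin | c9ccccc9COc1cc(OCc9ccccc9)c2c(c1Br)O[C@H](c1ccc(OCc9ccccc9)c(OCc9ccccc9)c1)[C@H](O)C2 | intermediate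
24 | 4β-(2-hydroxyethoxy)-5,7,3',4'-tetra-O-benzyl-(−)-epicatechin | c9ccccc9COc1cc(OCc9ccccc9)c2c(c1)O[C@H](c1ccc(OCc9ccccc9)c(OCc9ccccc9)c1)[C@H](O)[C@H]2OCCO | intermediate
25 | 5,7,3',4'-tetra-O-benzylepicatechin-(4β→6)-8-bromo-5,7,3',4'-tetra-O-benzylepicatechin | c1c(OCc9ccccc9)cc(OCc9ccccc9)c2c1O[C@H](c3ccc(OCc9ccccc9)c(OCc9ccccc9)c3)[C@H](O)[C@H]2c4c(OCc9ccccc9)c(Br)c5c(c4OCc9ccccc9)C[C@@H](O)[C@@H](c6ccc(OCc9ccccc9)c(OCc9ccccc9)c6)O5 | intermediate
26 | pentadeca-O-benzyl tetramer, 8-bromo on unit 4 | c9ccccc9COc1ccc([C@H]2Oc3cc(OCc9ccccc9)c([C@H]4c5c(OCc9ccccc9)cc(OCc9ccccc9)cc5O[C@H](c5ccc(OCc9ccccc9)c(OCc9ccccc9)c5)[C@@H]4O)c(OCc9ccccc9)c3[C@H](c3c(OCc9ccccc9)cc(OCc9ccccc9)c4c3O[C@H](c3ccc(OCc9ccccc9)c(OCc9ccccc9)c3)[C@H](O)[C@H]4c3c(OCc9ccccc9)c(Br)c4c(c3OCc9ccccc9)C[C@@H](O)[C@@H](c3ccc(OCc9ccccc9)c(OCc9ccccc9)c3)O4)[C@H]2O)cc1 | intermediate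
27 | epicatechin-(4β→6)-epiafzelechin-(4β→8)-epicatechin-(4β→6)-epicatechin | Oc1ccc([C@H]2Oc3cc(O)c([C@H]4c5c(O)cc(O)cc5O[C@H](c5ccc(O)c(O)c5)[C@@H]4O)c(O)c3[C@H](c3c(O)cc(O)c4c3O[C@H](c3ccc(O)c(O)c3)[C@H](O)[C@H]4c3c(O)cc4c(c3O)C[C@@H](O)[C@@H](c3ccc(O)c(O)c3)O4)[C@H]2O)cc1 | target

## Step count and least certain steps

Total: 20 steps. Longest linear sequence: 13 steps (1, 2, 4, 5, 6, 7, 8, 9, 12, 13, 14, 19, 20).

Step 8 (key step). The most likely failure is rearrangement of the activated oxirane by 1,2-hydride shift to a ketone, or ionisation at the aryloxy-bearing carbon, before ring closure; both would compete if the Lewis acid makes a free benzylic cation faster than the arene can reach it. Fallback with a different approach: give up the ring closure and attach the differentiated ring to a ready-made unit 1. The phenol 11 is sulfonylated (TsCl, Et3N) to 3,5-bis(benzyloxy)phenyl 4-methylbenzenesulfonate F1, and F1 (in excess) captures the C4 cation generated from 24 with BF3·OEt2 at the carbon between its two benzyloxy groups. This sets out from 11 and 24 and returns to the route at 13. Its weak point is regiochemistry on F1, because attack next to the sulfonate competes, which is why it is not the first choice.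

Step 7. The likely failure is opening of the activated oxirane by the phenoxide, or loss of configuration by ionisation of the alkoxyphosphonium intermediate, because the reacting carbon is benzylic to an alkoxy-substituted ring. Fallback: reverse the order of etherification and epoxidation. The allylic alcohol 9 is coupled with 11 under Mitsunobu conditions to (S,E)-1-[3,4-bis(benzyloxy)phenyl]-3-[2,6-bis(benzyloxy)-4-(tosyloxy)phenyl]allyl 3,5-bis(benzyloxy)phenyl ether F2, and F2 is epoxidised with the same L-series ketone and KHSO5. This sets out from 9 and returns at 12. The price is the risk of allylic transposition during the etherification, which the electron-poor para sulfonate reduces but does not remove.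

Step 6. The likely failures are poor facial selectivity, because the 2,6-disubstituted aryl ring is twisted out of the alkene plane and fits the spiro transition state badly, and competing oxidation of the doubly activated carbinol by the dioxirane. Fallback: hydroxyl-directed epoxidation in place of reagent-controlled oxygen transfer, with Ti(OiPr)4, diisopropyl L-(+)-tartrate and tert-butyl hydroperoxide on 9. This is the matched combination for this carbinol configuration and gives the erythro epoxy alcohol. It sets out from 9 and returns at 10 and makes no new compound.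

Step 14. The likely failure is hydride abstraction at the wrong benzylic position, above all the C4 methine of unit 1, which lies between two trioxygenated rings, followed by over-oxidation. Fallback: lower the electron density of the competing rings before oxidising. 19 is treated with NBS (3 equiv) to give the 6,8-dibromo (unit 1), 8-bromo (unit 2) derivative F3. Three bromines then flank the rings that would stabilise a cation at C4 of unit 1, but only one flanks ring A of unit 2. Oxidation with DDQ and ethylene glycol gives the 4β-(2-hydroxyethoxy) tribromide F4, which can no longer self-condense and is coupled 1:1 with 25 (BF3·OEt2) to the tetrabromo pentadeca-O-benzyl tetramer F5. Hydrogenolysis as in step 20 removes all four bromines. This sets out from 19 and returns at 27.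

Step 19. The likely failure is self-condensation of 20 through its own free ring A positions (C6 and C8 of unit 1, C8 of unit 2) in competition with the hindered dimer 25, and some attack at C6 of unit 3. Fallback: build the lower half one unit at a time with cheap monomers in excess and an orthogonal leaving group. 24 is converted with 2,6-dimethylbenzenethiol and BF3·OEt2 into 4β-(2,6-dimethylphenylthio)-5,7,3',4'-tetra-O-benzylepicatechin F6. F6 (in excess) is coupled through its C8 with 20 under BF3·OEt2, which leaves the thioether untouched, to give the trimer thioether F7. F7 is then activated with a thiophilic silver salt (AgBF4) in the presence of excess 23, whose only free position is C6. This sets out from 20, 23 and 24 and returns at 26.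

## Further compounds

F1 | step 8 | 3,5-bis(benzyloxy)phenyl 4-methylbenzenesulfonate | Cc1ccc(cc1)S(=O)(=O)Oc1cc(OCc2ccccc2)cc(OCc2ccccc2)c1
F2 | step 7 | (S,E)-1-[3,4-bis(benzyloxy)phenyl]-3-[2,6-bis(benzyloxy)-4-(tosyloxy)phenyl]allyl 3,5-bis(benzyloxy)phenyl ether | c9ccccc9COc1cc(OCc9ccccc9)cc(O[C@H](c2ccc(OCc9ccccc9)c(OCc9ccccc9)c2)/C=C/c2c(OCc9ccccc9)cc(OS(=O)(=O)c8ccc(C)cc8)cc2OCc9ccccc9)c1
F0 | step 6 | none | none
F3 | step 14 | 6,8-dibromo (unit 1), 8-bromo (unit 2) derivative of 19 | c9ccccc9COc1ccc([C@H]2Oc3c(Br)c(OCc9ccccc9)c([C@H]4c5c(OCc9ccccc9)c(Br)c(OCc9ccccc9)c(Br)c5O[C@H](c5ccc(OCc9ccccc9)c(OCc9ccccc9)c5)[C@@H]4O)c(OCc9ccccc9)c3C[C@H]2O)cc1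
F4 | step 14 | 4β-(2-hydroxyethoxy) derivative of F3 (C4 of unit 2) | c9ccccc9COc1ccc([C@H]2Oc3c(Br)c(OCc9ccccc9)c([C@H]4c5c(OCc9ccccc9)c(Br)c(OCc9ccccc9)c(Br)c5O[C@H](c5ccc(OCc9ccccc9)c(OCc9ccccc9)c5)[C@@H]4O)c(OCc9ccccc9)c3[C@H](OCCO)[C@H]2O)cc1
F5 | step 14 | pentadeca-O-benzyl tetramer brominated at C6 and C8 of unit 1, C8 of unit 2 and C8 of unit 4 | c9ccccc9COc1ccc([C@H]2Oc3c(Br)c(OCc9ccccc9)c([C@H]4c5c(OCc9ccccc9)c(Br)c(OCc9ccccc9)c(Br)c5O[C@H](c5ccc(OCc9ccccc9)c(OCc9ccccc9)c5)[C@@H]4O)c(OCc9ccccc9)c3[C@H](c3c(OCc9ccccc9)cc(OCc9ccccc9)c4c3O[C@H](c3ccc(OCc9ccccc9)c(OCc9ccccc9)c3)[C@H](O)[C@H]4c3c(OCc9ccccc9)c(Br)c4c(c3OCc9ccccc9)C[C@@H](O)[C@@H](c3ccc(OCc9ccccc9)c(OCc9ccccc9)c3)O4)[C@H]2O)cc1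
F6 | step 19 | 4β-(2,6-dimethylphenylthio)-5,7,3',4'-tetra-O-benzylepicatechin | c9ccccc9COc1cc(OCc9ccccc9)c2c(c1)O[C@H](c1ccc(OCc9ccccc9)c(OCc9ccccc9)c1)[C@H](O)[C@H]2Sc1c(C)cccc1C
F7 | step 19 | protected unit 1-(4β→6)-unit 2-(4β→8)-unit 3 trimer with a 4β-(2,6-dimethylphenylthio) group on unit 3 | c9ccccc9COc1ccc([C@H]2Oc3cc(OCc9ccccc9)c([C@H]4c5c(OCc9ccccc9)cc(OCc9ccccc9)cc5O[C@H](c5ccc(OCc9ccccc9)c(OCc9ccccc9)c5)[C@@H]4O)c(OCc9ccccc9)c3[C@H](c3c(OCc9ccccc9)cc(OCc9ccccc9)c4c3O[C@H](c3ccc(OCc9ccccc9)c(OCc9ccccc9)c3)[C@H](O)[C@H]4Sc3c(C)cccc3C)[C@H]2O)cc1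
A1 | alternative 1 | silicon-bridged unit 3-(4β→6)-unit 4 dimer (dibenzo-dioxasilocine) | c9ccccc9COc1cc(O[Si](C(C)C)(C(C)C)Oc3c5c(OCc9ccccc9)cc4c3C[C@@H](OCc9ccccc9)[C@@H](c3ccc(OCc9ccccc9)c(OCc9ccccc9)c3)O4)c2c(c1)O[C@H](c1ccc(OCc9ccccc9)c(OCc9ccccc9)c1)[C@H](OCc9ccccc9)[C@H]25
A2 | alternative 1 | silicon-tethered 4β-ethoxy precursor of A1 | c9ccccc9COc1cc(O[Si](C(C)C)(C(C)C)Oc3cc(OCc9ccccc9)cc4c3C[C@@H](OCc9ccccc9)[C@@H](c3ccc(OCc9ccccc9)c(OCc9ccccc9)c3)O4)c2c(c1)O[C@H](c1ccc(OCc9ccccc9)c(OCc9ccccc9)c1)[C@H](OCc9ccccc9)[C@H]2OCC
A3 | alternative 2 | protected tetramer with unit 2 as 3-benzyloxy-4-aryl-3,4-dihydrocoumarin | O=C2Oc3cc(OCc9ccccc9)c([C@H]4c5c(OCc9ccccc9)cc(OCc9ccccc9)cc5O[C@H](c5ccc(OCc9ccccc9)c(OCc9ccccc9)c5)[C@@H]4OCc9ccccc9)c(OCc9ccccc9)c3[C@H](c3c(OCc9ccccc9)cc(OCc9ccccc9)c4c3O[C@H](c3ccc(OCc9ccccc9)c(OCc9ccccc9)c3)[C@H](OCc9ccccc9)[C@H]4c3c(OCc9ccccc9)cc4c(c3OCc9ccccc9)C[C@@H](OCc9ccccc9)[C@@H](c3ccc(OCc9ccccc9)c(OCc9ccccc9)c3)O4)[C@H]2OCc9ccccc9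
A4 | alternative 2 | benzhydrol precursor of the ortho-quinone methide (carbinol configuration undefined) | Oc3cc(OCc9ccccc9)c([C@H]4c5c(OCc9ccccc9)cc(OCc9ccccc9)cc5O[C@H](c5ccc(OCc9ccccc9)c(OCc9ccccc9)c5)[C@@H]4OCc9ccccc9)c(OCc9ccccc9)c3C(O)c3c(OCc9ccccc9)cc(OCc9ccccc9)c4c3O[C@H](c3ccc(OCc9ccccc9)c(OCc9ccccc9)c3)[C@H](OCc9ccccc9)[C@H]4c3c(OCc9ccccc9)cc4c(c3OCc9ccccc9)C[C@@H](OCc9ccccc9)[C@@H](c3ccc(OCc9ccccc9)c(OCc9ccccc9)c3)O4
A5 | alternative 3 | protected unit 1 (3-O-benzyl) with a MOM-differentiated phloroglucinol ring at C4 | c9ccccc9COc1cc(OCc9ccccc9)c2c(c1)O[C@H](c1ccc(OCc9ccccc9)c(OCc9ccccc9)c1)[C@H](OCc9ccccc9)[C@H]2c1c(OCc9ccccc9)cc(OCOC)cc1OCc9ccccc9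
A6 | alternative 3 | open-chain phenol precursor of A5 (1,1,3-triaryl-2-benzyloxypropane) | c9ccccc9COc1cc(OCc9ccccc9)c(c(O)c1)[C@H](c1c(OCc9ccccc9)cc(OCOC)cc1OCc9ccccc9)[C@@H](OCc9ccccc9)Cc1ccc(OCc9ccccc9)c(OCc9ccccc9)c1
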